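**Strategy.** The route rests on C2, the lone stereocentre, which is simultaneously α to the C1 aryl ketone of ring A (the syringyl ring), bonded to the phenolic oxygen of ring B (the vanillic acid ring) and the carrier of the C3 hydroxymethyl group. This is the pattern left when a ketocarbene carbon is captured by a phenol O–H and the resulting enol is intercepted by formaldehyde. One cocatalysed operation should therefore form O–C2, C2–C3 and the (S) centre without closing a ring. The precursors are a MOM-protected ring A diazomethyl ketone, tert-butyl vanillate and monomeric formaldehyde; one acidolysis then frees phenol and acid.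

Key step: step 4

Remark on the chemistry: the sense of induction of the chiral phosphoric acid cannot be predicted with confidence for this substrate combination. The (R)-configured catalyst is written; its mirror image would be used should it deliver the (2R) product.

Remark on the chemistry: formaldehyde is bought as paraformaldehyde and depolymerised thermally into dry THF just before use. This reagent preparation is not counted as a step.

**Step 1**
Reactants: 1 acetosyringone, 1-(4-hydroxy-3,5-dimethoxyphenyl)ethan-1-one
Product: 2 1-[4-(methoxymethoxy)-3,5-dimethoxyphenyl]ethan-1-one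
Conditions: MOMCl, iPr2NEt, CH2Cl2, 0 °C to rt
Reagents that add atoms: chloromethyl methyl ether (MOMCl), COCCl
Why: Williamson-type O-alkylation: iPr2NEt deprotonates the acidic para-acyl phenol and the phenoxide displaces chloride from the highly reactive α-chloro ether, installing a MOM acetal that withstands LiHMDS and the carbene step and is removed by acid in step 5.

**Step 2**
Reactants: 2 1-[4-(methoxymethoxy)-3,5-dimethoxyphenyl]ethan-1-one
Product: 4 2-diazo-1-[4-(methoxymethoxy)-3,5-dimethoxyphenyl]ethan-1-one, via trifluoroacetyl diketone 3 (not isolated)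
Conditions: a) LiHMDS, THF, −78 °C, then CF3CO2CH2CF3; cold dil. HCl quench, crude 3 carried on; b) p-ABSA, Et3N, H2O (1 equiv), MeCN, rt
Reagents that add atoms: 4-acetamidobenzenesulfonyl azide (p-ABSA), CC(=O)Nc1ccc(cc1)S(=O)(=O)N=[N+]=[N-] (supplies both diazo nitrogens of 4); 2,2,2-trifluoroethyl trifluoroacetate, O=C(OCC(F)(F)F)C(F)(F)F (its trifluoroacetyl group is carried only in 3)
Why: Deacylative (detrifluoroacetylative) Regitz-type diazo transfer: Claisen trifluoroacetylation of the kinetic lithium enolate of 2 gives the acidic diketone 3, whose triethylammonium enolate adds to the sulfonyl azide and fragments with transfer of the trifluoroacetyl group to the sulfonamide nitrogen, a standard way from aryl methyl ketones to diazomethyl ketones that leaves the MOM acetal alone.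

**Step 3**
Reactants: 5 vanillic acid, 4-hydroxy-3-methoxybenzoic acid
Product: 6 tert-butyl 4-hydroxy-3-methoxybenzoate (tert-butyl vanillate)
Conditions: Me2NCH(OtBu)2, toluene, 80 °C
Reagents that add atoms: N,N-dimethylformamide di-tert-butyl acetal, CN(C)C(OC(C)(C)C)OC(C)(C)C
Why: Carboxylic acid O-alkylation by a formamide acetal: the acid protonates the acetal, which collapses to DMF and a tert-butyl cation captured within the ion pair by the carboxylate, while the far less acidic phenol is not alkylated and stays free for step 4.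

**Step 4**
Reactants: 4 2-diazo-1-[4-(methoxymethoxy)-3,5-dimethoxyphenyl]ethan-1-one; 6 tert-butyl 4-hydroxy-3-methoxybenzoate; 7 formaldehyde (monomer in dry THF)
Product: 9 tert-butyl 4-{[(2S)-3-hydroxy-1-[4-(methoxymethoxy)-3,5-dimethoxyphenyl]-1-oxopropan-2-yl]oxy}-3-methoxybenzoate, via α-aryloxy enol 8 (not isolated)
Conditions: Rh2(OAc)4 (2 mol %), (R)-TRIP [(R)-3,3′-bis(2,4,6-triisopropylphenyl)-BINOL hydrogen phosphate] (10 mol %), 6 (1.5 equiv), 7 (5 equiv), dry CH2Cl2/THF, −20 °C, 4 added over several hours by syringe pump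
Reagents that add atoms: none
Why: Proposed new method: Rh2(OAc)4 should expel N2 from 4 to give an electrophilic rhodium carbene, which the phenolic oxygen of 6 attacks to form a catalyst-associated oxonium ylide that relaxes by proton transfer to the α-aryloxy enol 8; the phosphoric acid is expected to hydrogen-bond the enol O–H through its P=O oxygen and formaldehyde through its P–OH, so that the aldol C2–C3 bond forms inside this assembly before the competing 1,2-hydrogen shift can deliver the simple O–H insertion product. The closest known reaction type is the interception of alcohol-derived oxonium ylides, generated from aryldiazoacetates under Rh2(OAc)4, by aldehydes or imines under chiral phosphoric acid cocatalysis; the untested points are a phenol as the O–H partner, formaldehyde as the electrophile and an acceptor-only diazoketone as the carbene source in one reaction. No ring is closed. C2 is the only new stereocentre and is set by the catalyst, whose 3,3′-aryl groups should shield one face of the bound enol so that formaldehyde is delivered to the face leading to (S). The step needs chemoselectivity for three-component trapping over two-component O–H insertion, carbene dimerisation and insertion into the primary alcohol of 9, and this is served by the unhindered terminal carbene carbon of 4, the acidic unhindered phenol of 6 used in excess, the high electrophilicity of monomeric formaldehyde, slow addition of 4 and low temperature. The near-neutral medium should leave the enolisable C2–H, the MOM acetal and the tert-butyl ester untouched.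

**Step 5**
Reactants: 9 tert-butyl 4-{[(2S)-3-hydroxy-1-[4-(methoxymethoxy)-3,5-dimethoxyphenyl]-1-oxopropan-2-yl]oxy}-3-methoxybenzoate
Product: 10 4-{[(2S)-3-hydroxy-1-(4-hydroxy-3,5-dimethoxyphenyl)-1-oxopropan-2-yl]oxy}-3-methoxybenzoic acid (CNP0507417.2)
Conditions: TFA/CH2Cl2 (1:3), H2O (5 equiv), 0 °C to rt; evaporation from toluene; aq. MeOH, rt (cleaves any C3 trifluoroacetate)
Reagents that add atoms: none
Why: Global acidolysis: the tert-butyl ester is cleaved by alkyl–oxygen fission to isobutene and the MOM acetal is hydrolysed through its oxocarbenium ion, the added water trapping the cationic fragments, and because no base is present the C2 centre next to the ketone should keep its configuration.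

**Compound list**
1 | acetosyringone, 1-(4-hydroxy-3,5-dimethoxyphenyl)ethan-1-one | CC(=O)c1cc(OC)c(O)c(OC)c1 | starting material
2 | 1-[4-(methoxymethoxy)-3,5-dimethoxyphenyl]ethan-1-one | CC(=O)c1cc(OC)c(OCOC)c(OC)c1 | intermediate
3 | 4,4,4-trifluoro-1-[4-(methoxymethoxy)-3,5-dimethoxyphenyl]butane-1,3-dione (trifluoroacetyl diketone, not isolated) | COCOc1c(OC)cc(C(=O)CC(=O)C(F)(F)F)cc1OC | intermediate
4 | 2-diazo-1-[4-(methoxymethoxy)-3,5-dimethoxyphenyl]ethan-1-one | COCOc1c(OC)cc(C(=O)C=[N+]=[N-])cc1OC | intermediate
5 | vanillic acid, 4-hydroxy-3-methoxybenzoic acid | COc1cc(C(=O)O)ccc1O | starting material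
6 | tert-butyl 4-hydroxy-3-methoxybenzoate (tert-butyl vanillate) | COc1cc(C(=O)OC(C)(C)C)ccc1O | intermediate
7 | formaldehyde (commercial as paraformaldehyde) | C=O | starting material
8 | tert-butyl 4-({2-hydroxy-2-[4-(methoxymethoxy)-3,5-dimethoxyphenyl]ethenyl}oxy)-3-methoxybenzoate (α-aryloxy enol, double-bond geometry not defined, not isolated) | COc1cc(C(=O)OC(C)(C)C)ccc1OC=C(O)c1cc(OC)c(OCOC)c(OC)c1 | intermediate
9 | tert-butyl 4-{[(2S)-3-hydroxy-1-[4-(methoxymethoxy)-3,5-dimethoxyphenyl]-1-oxopropan-2-yl]oxy}-3-methoxybenzoate | COc1cc(C(=O)OC(C)(C)C)ccc1O[C@@H](CO)C(=O)c1cc(OC)c(OCOC)c(OC)c1 | intermediate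
10 | 4-{[(2S)-3-hydroxy-1-(4-hydroxy-3,5-dimethoxyphenyl)-1-oxopropan-2-yl]oxy}-3-methoxybenzoic acid | COc1cc(C(=O)O)ccc1O[C@@H](CO)C(=O)c1cc(OC)c(O)c(OC)c1 | target

**Total step count:** 5.
**Longest linear sequence:** 4 steps (1 to 2 to 4 to 9 to 10, that is steps 1, 2, 4 and 5).

**Steps most likely to fail**

1. Step 4 (key step).
- What may go wrong: the 1,2-hydrogen shift of the ylide or enol may outrun aldol capture, so that two-component O–H insertion dominates. Carbene dimerisation or insertion into the newly formed primary alcohol may consume the diazoketone. Facial discrimination of the enol by the phosphoric acid may be poor, giving low enantiomeric purity.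
- Fallback (known chemistry, sets out from 6, returns at 9): phenol 6 is O-alkylated with commercial (R)-4-benzyl-3-(chloroacetyl)-1,3-oxazolidin-2-one (K2CO3, NaI, acetone) to the imide tert-butyl 4-{2-[(4R)-4-benzyl-2-oxo-1,3-oxazolidin-3-yl]-2-oxoethoxy}-3-methoxybenzoate F1. Commercial syringaldehyde is MOM-protected as in step 1 to 4-(methoxymethoxy)-3,5-dimethoxybenzaldehyde F2. An Evans syn-aldol reaction of F1 (Bu2BOTf, iPr2NEt, CH2Cl2, −78 °C) with F2 should give tert-butyl 4-{[(2R,3S)-1-[(4R)-4-benzyl-2-oxo-1,3-oxazolidin-3-yl]-3-hydroxy-3-[4-(methoxymethoxy)-3,5-dimethoxyphenyl]-1-oxopropan-2-yl]oxy}-3-methoxybenzoate F3, the auxiliary fixing the configuration of the future C2. Reductive removal of the auxiliary (NaBH4, THF/H2O, 0 °C) should give the diol tert-butyl 4-{[(1S,2S)-1,3-dihydroxy-1-[4-(methoxymethoxy)-3,5-dimethoxyphenyl]propan-2-yl]oxy}-3-methoxybenzoate F4. Chemoselective oxidation of its benzylic alcohol with DDQ (CH2Cl2, rt), which leaves the primary alcohol alone and erases the carbinol centre, returns to 9 with C2 as (S).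

2. Step 5.
- What may go wrong: acid-promoted enolisation at C2 may erode enantiomeric purity. The β-hydroxy ketone may dehydrate to the enone. The C3 hydroxyl or ring A may capture the methoxymethyl cation or the formaldehyde released from the MOM group.
- Fallback (sets out from 1 and 5, returns at 10): the acid-labile groups are exchanged for benzyl groups so that the final unveiling is a neutral hydrogenolysis. O-Benzylation of 1 (BnBr, K2CO3, DMF) would give 1-[4-(benzyloxy)-3,5-dimethoxyphenyl]ethan-1-one F5. The sequence of step 2 applied to F5 would pass through 1-[4-(benzyloxy)-3,5-dimethoxyphenyl]-4,4,4-trifluorobutane-1,3-dione F6, taken on crude, to 1-[4-(benzyloxy)-3,5-dimethoxyphenyl]-2-diazoethan-1-one F7. Carboxylate benzylation of 5 (BnBr, KHCO3, DMF) would give benzyl 4-hydroxy-3-methoxybenzoate F8. The coupling of step 4 with F7, F8 and 7 would give benzyl 4-{[(2S)-1-[4-(benzyloxy)-3,5-dimethoxyphenyl]-3-hydroxy-1-oxopropan-2-yl]oxy}-3-methoxybenzoate F9. Hydrogenolysis of both benzyl groups (H2, Pd/C, EtOAc, rt, stopped at full debenzylation) would give 10.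

3. Step 2.
- What may go wrong: Claisen trifluoroacetylation may be incomplete, or retro-Claisen loss of the trifluoroacetyl group before diazo transfer may return the methyl ketone.
- Fallback (sets out from 2, returns at 4): the diazo group is built by substitution and elimination instead of diazo transfer. Ketone 2 is converted (LiHMDS, TMSCl, THF, −78 °C) into trimethyl({1-[4-(methoxymethoxy)-3,5-dimethoxyphenyl]ethenyl}oxy)silane F10. Bromination with NBS (THF, 0 °C) under non-acidic conditions gives 2-bromo-1-[4-(methoxymethoxy)-3,5-dimethoxyphenyl]ethan-1-one F11. Treatment of F11 with N,N′-ditosylhydrazine and DBU (THF, 0 °C) leads to 4 by N-alkylation and twofold loss of sulfinate.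

**Further compounds**
F1 | step 4 | tert-butyl 4-{2-[(4R)-4-benzyl-2-oxo-1,3-oxazolidin-3-yl]-2-oxoethoxy}-3-methoxybenzoate | COc1cc(C(=O)OC(C)(C)C)ccc1OCC(=O)N1[C@H](Cc2ccccc2)COC1=O
F2 | step 4 | 4-(methoxymethoxy)-3,5-dimethoxybenzaldehyde | COCOc1c(OC)cc(C=O)cc1OC
F3 | step 4 | tert-butyl 4-{[(2R,3S)-1-[(4R)-4-benzyl-2-oxo-1,3-oxazolidin-3-yl]-3-hydroxy-3-[4-(methoxymethoxy)-3,5-dimethoxyphenyl]-1-oxopropan-2-yl]oxy}-3-methoxybenzoate | COc1cc(C(=O)OC(C)(C)C)ccc1O[C@H]([C@@H](O)c1cc(OC)c(OCOC)c(OC)c1)C(=O)N1[C@H](Cc2ccccc2)COC1=O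
F4 | step 4 | tert-butyl 4-{[(1S,2S)-1,3-dihydroxy-1-[4-(methoxymethoxy)-3,5-dimethoxyphenyl]propan-2-yl]oxy}-3-methoxybenzoate | COc1cc(C(=O)OC(C)(C)C)ccc1O[C@@H](CO)[C@@H](O)c1cc(OC)c(OCOC)c(OC)c1
F5 | step 5 | 1-[4-(benzyloxy)-3,5-dimethoxyphenyl]ethan-1-one | CC(=O)c1cc(OC)c(OCc2ccccc2)c(OC)c1
F6 | step 5 | 1-[4-(benzyloxy)-3,5-dimethoxyphenyl]-4,4,4-trifluorobutane-1,3-dione | COc1cc(C(=O)CC(=O)C(F)(F)F)cc(OC)c1OCc1ccccc1
F7 | step 5 | 1-[4-(benzyloxy)-3,5-dimethoxyphenyl]-2-diazoethan-1-one | COc1cc(C(=O)C=[N+]=[N-])cc(OC)c1OCc1ccccc1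
F8 | step 5 | benzyl 4-hydroxy-3-methoxybenzoate | COc1cc(C(=O)OCc2ccccc2)ccc1O
F9 | step 5 | benzyl 4-{[(2S)-1-[4-(benzyloxy)-3,5-dimethoxyphenyl]-3-hydroxy-1-oxopropan-2-yl]oxy}-3-methoxybenzoate | COc1cc(C(=O)OCc2ccccc2)ccc1O[C@@H](CO)C(=O)c1cc(OC)c(OCc2ccccc2)c(OC)c1
F10 | step 2 | trimethyl({1-[4-(methoxymethoxy)-3,5-dimethoxyphenyl]ethenyl}oxy)silane | COCOc1c(OC)cc(C(=C)O[Si](C)(C)C)cc1OC
F11 | step 2 | 2-bromo-1-[4-(methoxymethoxy)-3,5-dimethoxyphenyl]ethan-1-one | COCOc1c(OC)cc(C(=O)CBr)cc1OC
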